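**Retrosynthetic overview**

- The target is an upper 4-arylflavan-3-ol (2R,3S,4R, all-trans) whose C4 is bonded to ring B of a lower 2,3-cis flavan-3-ol (2S,3S). The strategy rests on upper C4 being a doubly benzylic methine joined to C4a of the 7-oxygenated ring A and to a ring-B carbon that lies para to an oxygen.
- Key disconnection: upper C4–C4a, closed last by intramolecular Friedel–Crafts attack of a 3-benzyloxyphenyl ether (already attached through O1–C2) on a C4 cation bridged by the C3 acetate. C2 and C3 come from a Juliá–Colonna chalcone epoxide, reduced and then opened at C2 by 3-(benzyloxy)phenol.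
- Lower unit: the bromine kept on ring B is lithiated and acylated with an (S)-2-benzyloxy-3-arylpropanoic Weinreb amide made from methyl (S)-glycidate. Chelation-controlled reduction and Mitsunobu closure of O1–C2 with inversion give the cis ring, and hydrogenolysis ends the route.
- Ring order: upper ring C (step 9), then lower ring C (step 20).

Key step: step 9

Remark on the chemistry: the aryl ether is introduced on the epoxy alcohol, not the epoxy ketone, because a β-aryloxy ketone can lose the phenol by β-elimination under base and the epoxy ketone can rearrange under Lewis acid. The resulting diol is acetylated on both oxygens, so the C4 oxygen leaves as acetate in the key step. Open-chain intermediates are numbered C2–C4 as in the flavan they become; some CIP labels at C3 and C4 change with the substituents although the spatial arrangement does not.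

**Route**

Step 1
Reactants: 1 3,4-bis(benzyloxy)benzaldehyde
Product: 2 4,5-bis(benzyloxy)-2-bromobenzaldehyde
Conditions: Br2, NaOAc, AcOH, rt
Reagents that add atoms: bromine, BrBr
Why: Electrophilic aromatic bromination should go to the position para to the 3-benzyloxy group and ortho to the formyl group, the most activated unhindered site of a 3,4-dialkoxybenzaldehyde.

Step 2
Reactants: 2 4,5-bis(benzyloxy)-2-bromobenzaldehyde
Product: 3 1-[4,5-bis(benzyloxy)-2-bromophenyl]ethan-1-ol (racemic)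
Conditions: MeMgBr, THF, 0 °C; then water
Reagents that add atoms: methylmagnesium bromide, C[Mg]Br
Why: Grignard addition to the aldehyde should give the secondary benzylic alcohol as a racemate (the centre is removed in step 3), the aryl bromide being inert to MeMgBr at 0 °C.

Step 3
Reactants: 3 1-[4,5-bis(benzyloxy)-2-bromophenyl]ethan-1-ol
Product: 4 1-[4,5-bis(benzyloxy)-2-bromophenyl]ethan-1-one
Conditions: Dess–Martin periodinane, CH2Cl2, rt
Reagents that add atoms: none
Why: Dess–Martin oxidation converts a secondary benzylic alcohol into the aryl methyl ketone under mild conditions that spare benzyl ethers and the aryl bromide.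

Step 4
Reactants: 4 1-[4,5-bis(benzyloxy)-2-bromophenyl]ethan-1-one; 1 3,4-bis(benzyloxy)benzaldehyde
Product: 5 (E)-1-[4,5-bis(benzyloxy)-2-bromophenyl]-3-[3,4-bis(benzyloxy)phenyl]prop-2-en-1-one
Conditions: KOH, EtOH/THF, rt
Reagents that add atoms: none
Why: Claisen–Schmidt condensation of the methyl ketone with the non-enolisable aldehyde, followed by dehydration, should give the (E)-chalcone.

Step 5
Reactants: 5 (E)-chalcone
Product: 6 [4,5-bis(benzyloxy)-2-bromophenyl][(2R,3S)-3-[3,4-bis(benzyloxy)phenyl]oxiran-2-yl]methanone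
Conditions: poly-L-leucine, urea·H2O2, DBU, THF, rt
Reagents that add atoms: urea–hydrogen peroxide, NC(N)=O.OO
Why: In the Juliá–Colonna epoxidation the hydroperoxide anion adds to one enone face held by the helical L-polypeptide and closes to the trans-(2R,3S)-epoxy ketone, the sense established for chalcones, which sets the future C3 and (before inversion) C2.

Step 6
Reactants: 6 (2R,3S)-epoxy ketone
Product: 7 [4,5-bis(benzyloxy)-2-bromophenyl][(2S,3S)-3-[3,4-bis(benzyloxy)phenyl]oxiran-2-yl]methanol (both carbinol epimers)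
Conditions: NaBH4, MeOH/THF, −20 °C
Reagents that add atoms: none
Why: Borohydride 1,2-reduction of the ketone leaves the epoxide intact, and the new carbinol centre (C4) may form as both epimers because it is ionised in step 9.

Step 7
Reactants: 7 epoxy alcohol; 8 3-(benzyloxy)phenol
Product: 9 (2S,3R)-1-[4,5-bis(benzyloxy)-2-bromophenyl]-3-[3,4-bis(benzyloxy)phenyl]-3-[3-(benzyloxy)phenoxy]propane-1,2-diol (both C1 epimers)
Conditions: Ti(OiPr)4 (1.5 equiv), 8 (3 equiv), toluene, rt → 40 °C; aq potassium sodium tartrate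
Reagents that add atoms: none
Why: In this titanium-assisted, distal-selective opening of a 2,3-epoxy alcohol the carbinol and epoxide oxygens bind titanium and the aryloxide attacks the benzylic epoxide carbon from the rear, so C2 is set (R) by inversion while the C3–O bond is untouched.

Step 8
Reactants: 9 diol
Product: 10 (2R,3R)-1-[4,5-bis(benzyloxy)-2-bromophenyl]-3-[3,4-bis(benzyloxy)phenyl]-3-[3-(benzyloxy)phenoxy]propane-1,2-diyl diacetate (both C1 epimers)
Conditions: Ac2O, pyridine, DMAP (cat.), CH2Cl2, rt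
Reagents that add atoms: acetic anhydride, CC(=O)OC(C)=O
Why: DMAP-catalysed acylation of both secondary hydroxyls places the participating acetate on O3 and turns the C4 hydroxyl into the leaving group, with no stereocentre touched.

Step 9
Reactants: 10 open-chain C2 aryl ether 3,4-diacetate
Product: 12 (2R,3S,4S)-7-(benzyloxy)-4-[4,5-bis(benzyloxy)-2-bromophenyl]-2-[3,4-bis(benzyloxy)phenyl]chroman-3-yl acetate, via acetoxonium ion 11 (not isolated)
Conditions: TMSOTf (0.2 equiv), 4 Å MS, CH2Cl2, −40 → 0 °C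
Reagents that add atoms: none
Why: TMSOTf silylates and ionises the benzylic C4 acetate to a cation stabilised by the para-benzyloxy group of lower ring B, and the C3 acetate captures it as the 2-methyl-1,3-dioxolan-2-ylium ion 11, which bridges C3–C4, blocks hydride or aryl shift and makes both C4 epimers converge. The closest known reactions are the acid-promoted intramolecular Friedel–Crafts benzylation of 3-aryloxy-1-arylpropyl derivatives to 4-arylchromans and the 3-O-acyl-directed 3,4-trans substitution at C4 of flavans, the counterpart of 1,2-trans glycosylation. Upper ring C closes by formation of C4–C4a in a six-membered, chair-like Friedel–Crafts closure through the O1–C2 tether (endo with respect to the attacked arene π bond, the leaving group exocyclic). The new C4 centre is controlled by the acetoxonium bridge and the equatorial preference of the aryl groups, so the arene should add anti to the C3 oxygen and give the all-equatorial 2,3-trans-3,4-trans isomer, while C2 and C3 are carried over unchanged. The step needs ionisation at C4 and not at the C2 benzylic aryl ether, which the acetate secures as the only Lewis-basic leaving group; it needs attack by the resorcinol-type ring and not by the catechol ring on C2 (which would give an indane), secured by the higher nucleophilicity of the carbon para to benzyloxy and by the six- over five-membered transition state; and it needs attack at that carbon and not at the one between the two oxygens, secured by sterics.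

Step 10
Reactants: 12 flavan-3-yl acetate
Product: 13 (2R,3S,4S)-7-(benzyloxy)-4-[4,5-bis(benzyloxy)-2-bromophenyl]-2-[3,4-bis(benzyloxy)phenyl]chroman-3-ol
Conditions: K2CO3 (cat.), MeOH/THF, rt
Reagents that add atoms: none
Why: Base-catalysed transesterification (Zemplén-type methanolysis) removes the acetate without touching a stereocentre, since benzylated flavans do not epimerise under these conditions.

Step 11
Reactants: 13 flavan-3-ol
Product: 14 (2R,3S,4S)-3,7-bis(benzyloxy)-4-[4,5-bis(benzyloxy)-2-bromophenyl]-2-[3,4-bis(benzyloxy)phenyl]chromane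
Conditions: NaH, BnBr, Bu4NI (cat.), DMF, 0 °C → rt
Reagents that add atoms: benzyl bromide, BrCc1ccccc1
Why: Williamson etherification of the sodium alkoxide installs a 3-O-benzyl group that tolerates organolithium chemistry and is removed in the final hydrogenolysis.

Step 12
Reactants: 8 3-(benzyloxy)phenol
Product: 15 5-(benzyloxy)-2-iodophenol
Conditions: I2, NaHCO3, THF/H2O, 0 °C → rt
Reagents that add atoms: iodine, II
Why: Electrophilic iodination of the phenoxide should occur ortho to the hydroxyl and para to the benzyloxy group, the regiochemistry known for 3-alkoxyphenols under these conditions.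

Step 13
Reactants: 15 5-(benzyloxy)-2-iodophenol
Product: 16 2-(allyloxy)-4-(benzyloxy)-1-iodobenzene
Conditions: allyl bromide, K2CO3, DMF, rt
Reagents that add atoms: allyl bromide, C=CCBr
Why: Williamson allylation masks the phenol as an ether that survives organometallic steps and is later removed selectively by zerovalent palladium.

Step 14
Reactants: 16 2-(allyloxy)-4-(benzyloxy)-1-iodobenzene; 17 methyl (S)-glycidate
Product: 19 methyl (S)-3-[2-(allyloxy)-4-(benzyloxy)phenyl]-2-hydroxypropanoate, via aryl Grignard reagent 18 (not isolated)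
Conditions: i-PrMgCl·LiCl, THF, −20 °C; then CuI (10 mol%), 17, −40 → −20 °C
Reagents that add atoms: none
Why: Iodine–magnesium exchange followed by copper-catalysed SN2 opening of the glycidic ester at its unsubstituted carbon leaves the stereocentre (later lower C3) untouched as (S).

Step 15
Reactants: 19 hydroxy ester
Product: 20 methyl (S)-3-[2-(allyloxy)-4-(benzyloxy)phenyl]-2-(benzyloxy)propanoate
Conditions: BnBr, Ag2O, CH2Cl2, rt, dark
Reagents that add atoms: benzyl bromide, BrCc1ccccc1
Why: Silver-oxide-mediated Williamson benzylation works without a base strong enough to enolise the ester, so the (S) centre should be kept.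

Step 16
Reactants: 20 benzyloxy ester
Product: 21 (S)-3-[2-(allyloxy)-4-(benzyloxy)phenyl]-2-(benzyloxy)-N-methoxy-N-methylpropanamide
Conditions: MeNH(OMe)·HCl, i-PrMgCl, THF, −20 → 0 °C
Reagents that add atoms: N,O-dimethylhydroxylamine hydrochloride, CNOC.Cl
Why: Direct aminolysis of the ester by the chloromagnesium amide of N,O-dimethylhydroxylamine (Weinreb amide formation) proceeds at low temperature without racemisation of α-alkoxy esters.

Step 17
Reactants: 14 aryl bromide; 21 Weinreb amide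
Product: 23 (S)-3-[2-(allyloxy)-4-(benzyloxy)phenyl]-2-(benzyloxy)-1-{4,5-bis(benzyloxy)-2-[(2R,3S,4R)-3,7-bis(benzyloxy)-2-[3,4-bis(benzyloxy)phenyl]chroman-4-yl]phenyl}propan-1-one, via aryllithium 22 (not isolated)
Conditions: n-BuLi, THF, −78 °C; then 21, −78 → −40 °C; water
Reagents that add atoms: none
Why: Bromine–lithium exchange and Weinreb ketone synthesis, in which the chelated tetrahedral adduct prevents over-addition and the α-stereocentre is retained.

Step 18
Reactants: 23 α-benzyloxy ketone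
Product: 24 (1R,2S)-3-[2-(allyloxy)-4-(benzyloxy)phenyl]-2-(benzyloxy)-1-{4,5-bis(benzyloxy)-2-[(2R,3S,4R)-3,7-bis(benzyloxy)-2-[3,4-bis(benzyloxy)phenyl]chroman-4-yl]phenyl}propan-1-ol
Conditions: Zn(BH4)2, Et2O/CH2Cl2, −30 → 0 °C
Reagents that add atoms: none
Why: In this chelation-controlled (Cram chelate) reduction zinc bridges the ketone and α-benzyloxy oxygens and hydride adds from the face opposite the CH2Ar group, which should give the anti (1R,2S) alcohol.

Step 19
Reactants: 24 anti alcohol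
Product: 25 (1R,2S)-2-(benzyloxy)-3-[4-(benzyloxy)-2-hydroxyphenyl]-1-{4,5-bis(benzyloxy)-2-[(2R,3S,4R)-3,7-bis(benzyloxy)-2-[3,4-bis(benzyloxy)phenyl]chroman-4-yl]phenyl}propan-1-ol
Conditions: Pd(PPh3)4 (5 mol%), morpholine, THF, rt
Reagents that add atoms: none
Why: In this Tsuji–Trost deallylation zerovalent palladium ionises only the aryl allyl ether and morpholine traps the allyl fragment, freeing the phenol while benzyl ethers and the benzylic alcohol stay.

Step 20
Reactants: 25 phenol alcohol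
Product: 26 (2S,3S)-3,7-bis(benzyloxy)-2-{4,5-bis(benzyloxy)-2-[(2R,3S,4R)-3,7-bis(benzyloxy)-2-[3,4-bis(benzyloxy)phenyl]chroman-4-yl]phenyl}chromane
Conditions: PPh3, DIAD, toluene, 0 °C → rt
Reagents that add atoms: none
Why: In the intramolecular Mitsunobu etherification the phenol displaces the oxyphosphonium group at the benzylic carbon in a six-membered exo closure with inversion, turning the (1R) carbinol into lower C2 (S) and giving the 2,3-cis ring, a closure mode known in flavan-3-ol synthesis.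

Step 21
Reactants: 26 octabenzyl ether
Product: 27 (2R,3S,4R)-2-(3,4-dihydroxyphenyl)-4-{2-[(2S,3S)-3,7-dihydroxychroman-2-yl]-4,5-dihydroxyphenyl}chromane-3,7-diol
Conditions: H2 (1 atm), Pd(OH)2/C, THF/MeOH, rt
Reagents that add atoms: none
Why: Catalytic hydrogenolysis cleaves the eight benzyl ethers, while the flavan C2–O1 bonds and the C4–aryl bond are stable under these mild conditions.

**Compound list**

1 | 3,4-bis(benzyloxy)benzaldehyde | O=Cc1ccc(OCc2ccccc2)c(OCc2ccccc2)c1 | starting material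
2 | 4,5-bis(benzyloxy)-2-bromobenzaldehyde | O=Cc1cc(OCc2ccccc2)c(OCc2ccccc2)cc1Br | intermediate
3 | 1-[4,5-bis(benzyloxy)-2-bromophenyl]ethan-1-ol (racemic) | CC(O)c1cc(OCc2ccccc2)c(OCc2ccccc2)cc1Br | intermediate
4 | 1-[4,5-bis(benzyloxy)-2-bromophenyl]ethan-1-one | CC(=O)c1cc(OCc2ccccc2)c(OCc2ccccc2)cc1Br | intermediate
5 | (E)-1-[4,5-bis(benzyloxy)-2-bromophenyl]-3-[3,4-bis(benzyloxy)phenyl]prop-2-en-1-one | O=C(/C=C/c1ccc(OCc2ccccc2)c(OCc2ccccc2)c1)c1cc(OCc2ccccc2)c(OCc2ccccc2)cc1Br | intermediate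
6 | [4,5-bis(benzyloxy)-2-bromophenyl][(2R,3S)-3-[3,4-bis(benzyloxy)phenyl]oxiran-2-yl]methanone (trans-epoxy ketone) | O=C(c1cc(OCc2ccccc2)c(OCc2ccccc2)cc1Br)[C@@H]1O[C@H]1c1ccc(OCc2ccccc2)c(OCc2ccccc2)c1 | intermediate
7 | [4,5-bis(benzyloxy)-2-bromophenyl][(2S,3S)-3-[3,4-bis(benzyloxy)phenyl]oxiran-2-yl]methanol, both carbinol epimers (oxirane as in 6; the label at oxirane C2 changes by priority only) | OC(c1cc(OCc2ccccc2)c(OCc2ccccc2)cc1Br)[C@@H]1O[C@H]1c1ccc(OCc2ccccc2)c(OCc2ccccc2)c1 | intermediate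
8 | 3-(benzyloxy)phenol | Oc1cccc(OCc2ccccc2)c1 | starting material
9 | (2S,3R)-1-[4,5-bis(benzyloxy)-2-bromophenyl]-3-[3,4-bis(benzyloxy)phenyl]-3-[3-(benzyloxy)phenoxy]propane-1,2-diol, both C1 epimers (propane C1, C2, C3 = flavan C4, C3, C2) | OC(c1cc(OCc2ccccc2)c(OCc2ccccc2)cc1Br)[C@H](O)[C@@H](c1ccc(OCc2ccccc2)c(OCc2ccccc2)c1)Oc1cccc(OCc2ccccc2)c1 | intermediate
10 | (2R,3R)-1-[4,5-bis(benzyloxy)-2-bromophenyl]-3-[3,4-bis(benzyloxy)phenyl]-3-[3-(benzyloxy)phenoxy]propane-1,2-diyl diacetate, both C1 epimers (same spatial arrangement as 9); key-step precursor: open-chain C2 aryl ether, C3 acetate, C4 carbinol carried as its acetate | CC(=O)OC(c1cc(OCc2ccccc2)c(OCc2ccccc2)cc1Br)[C@H](OC(C)=O)[C@@H](c1ccc(OCc2ccccc2)c(OCc2ccccc2)c1)Oc1cccc(OCc2ccccc2)c1 | intermediate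
11 | 4-[4,5-bis(benzyloxy)-2-bromophenyl]-5-{(R)-[3,4-bis(benzyloxy)phenyl][3-(benzyloxy)phenoxy]methyl}-2-methyl-1,3-dioxolan-2-ylium triflate (acetoxonium ion bridging C3 and C4) | CC1=[O+]C(c2cc(OCc3ccccc3)c(OCc3ccccc3)cc2Br)[C@@H]([C@@H](c2ccc(OCc3ccccc3)c(OCc3ccccc3)c2)Oc2cccc(OCc3ccccc3)c2)O1.[O-]S(=O)(=O)C(F)(F)F | intermediate
12 | (2R,3S,4S)-7-(benzyloxy)-4-[4,5-bis(benzyloxy)-2-bromophenyl]-2-[3,4-bis(benzyloxy)phenyl]chroman-3-yl acetate (2,3-trans-3,4-trans; key-step product) | c1ccccc1COc1ccc2c(c1)O[C@H](c1ccc(OCc3ccccc3)c(OCc3ccccc3)c1)[C@@H](OC(C)=O)[C@@H]2c1cc(OCc2ccccc2)c(OCc2ccccc2)cc1Br | intermediate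
13 | (2R,3S,4S)-7-(benzyloxy)-4-[4,5-bis(benzyloxy)-2-bromophenyl]-2-[3,4-bis(benzyloxy)phenyl]chroman-3-ol | c1ccccc1COc1ccc2c(c1)O[C@H](c1ccc(OCc3ccccc3)c(OCc3ccccc3)c1)[C@@H](O)[C@@H]2c1cc(OCc2ccccc2)c(OCc2ccccc2)cc1Br | intermediate
14 | (2R,3S,4S)-3,7-bis(benzyloxy)-4-[4,5-bis(benzyloxy)-2-bromophenyl]-2-[3,4-bis(benzyloxy)phenyl]chromane | c1ccccc1COc1ccc2c(c1)O[C@H](c1ccc(OCc3ccccc3)c(OCc3ccccc3)c1)[C@@H](OCc1ccccc1)[C@@H]2c1cc(OCc2ccccc2)c(OCc2ccccc2)cc1Br | intermediate
15 | 5-(benzyloxy)-2-iodophenol | Oc1cc(OCc2ccccc2)ccc1I | intermediate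
16 | 2-(allyloxy)-4-(benzyloxy)-1-iodobenzene | C=CCOc1cc(OCc2ccccc2)ccc1I | intermediate
17 | methyl (S)-oxirane-2-carboxylate (methyl (S)-glycidate) | COC(=O)[C@@H]1CO1 | starting material
18 | [2-(allyloxy)-4-(benzyloxy)phenyl]magnesium chloride | C=CCOc1cc(OCc2ccccc2)ccc1[Mg]Cl | intermediate
19 | methyl (S)-3-[2-(allyloxy)-4-(benzyloxy)phenyl]-2-hydroxypropanoate | COC(=O)[C@@H](O)Cc1ccc(OCc2ccccc2)cc1OCC=C | intermediate
20 | methyl (S)-3-[2-(allyloxy)-4-(benzyloxy)phenyl]-2-(benzyloxy)propanoate | COC(=O)[C@@H](OCc1ccccc1)Cc1ccc(OCc2ccccc2)cc1OCC=C | intermediate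
21 | (S)-3-[2-(allyloxy)-4-(benzyloxy)phenyl]-2-(benzyloxy)-N-methoxy-N-methylpropanamide | CON(C)C(=O)[C@@H](OCc1ccccc1)Cc1ccc(OCc2ccccc2)cc1OCC=C | intermediate
22 | {4,5-bis(benzyloxy)-2-[(2R,3S,4R)-3,7-bis(benzyloxy)-2-[3,4-bis(benzyloxy)phenyl]chroman-4-yl]phenyl}lithium | c1ccccc1COc1ccc2c(c1)O[C@H](c1ccc(OCc3ccccc3)c(OCc3ccccc3)c1)[C@@H](OCc1ccccc1)[C@@H]2c1cc(OCc2ccccc2)c(OCc2ccccc2)cc1[Li] | intermediate
23 | (S)-3-[2-(allyloxy)-4-(benzyloxy)phenyl]-2-(benzyloxy)-1-{4,5-bis(benzyloxy)-2-[(2R,3S,4R)-3,7-bis(benzyloxy)-2-[3,4-bis(benzyloxy)phenyl]chroman-4-yl]phenyl}propan-1-one | c1ccccc1COc1ccc2c(c1)O[C@H](c1ccc(OCc3ccccc3)c(OCc3ccccc3)c1)[C@@H](OCc1ccccc1)[C@@H]2c1cc(OCc2ccccc2)c(OCc2ccccc2)cc1C(=O)[C@@H](OCc1ccccc1)Cc1ccc(OCc2ccccc2)cc1OCC=C | intermediate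
24 | (1R,2S)-3-[2-(allyloxy)-4-(benzyloxy)phenyl]-2-(benzyloxy)-1-{4,5-bis(benzyloxy)-2-[(2R,3S,4R)-3,7-bis(benzyloxy)-2-[3,4-bis(benzyloxy)phenyl]chroman-4-yl]phenyl}propan-1-ol (anti) | c1ccccc1COc1ccc2c(c1)O[C@H](c1ccc(OCc3ccccc3)c(OCc3ccccc3)c1)[C@@H](OCc1ccccc1)[C@@H]2c1cc(OCc2ccccc2)c(OCc2ccccc2)cc1[C@@H](O)[C@@H](OCc1ccccc1)Cc1ccc(OCc2ccccc2)cc1OCC=C | intermediate
25 | (1R,2S)-2-(benzyloxy)-3-[4-(benzyloxy)-2-hydroxyphenyl]-1-{4,5-bis(benzyloxy)-2-[(2R,3S,4R)-3,7-bis(benzyloxy)-2-[3,4-bis(benzyloxy)phenyl]chroman-4-yl]phenyl}propan-1-ol | c1ccccc1COc1ccc2c(c1)O[C@H](c1ccc(OCc3ccccc3)c(OCc3ccccc3)c1)[C@@H](OCc1ccccc1)[C@@H]2c1cc(OCc2ccccc2)c(OCc2ccccc2)cc1[C@@H](O)[C@@H](OCc1ccccc1)Cc1ccc(OCc2ccccc2)cc1O | intermediate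
26 | (2S,3S)-3,7-bis(benzyloxy)-2-{4,5-bis(benzyloxy)-2-[(2R,3S,4R)-3,7-bis(benzyloxy)-2-[3,4-bis(benzyloxy)phenyl]chroman-4-yl]phenyl}chromane (octabenzyl ether of the target) | c1ccccc1COc1ccc2c(c1)O[C@@H](c1cc(OCc3ccccc3)c(OCc3ccccc3)cc1[C@@H]1c3ccc(OCc4ccccc4)cc3O[C@H](c3ccc(OCc4ccccc4)c(OCc4ccccc4)c3)[C@H]1OCc1ccccc1)[C@@H](OCc1ccccc1)C2 | intermediate
27 | (2R,3S,4R)-2-(3,4-dihydroxyphenyl)-4-{2-[(2S,3S)-3,7-dihydroxychroman-2-yl]-4,5-dihydroxyphenyl}chromane-3,7-diol (CNP0244903.4) | Oc1ccc2c(c1)O[C@@H](c1cc(O)c(O)cc1[C@@H]1c3ccc(O)cc3O[C@H](c3ccc(O)c(O)c3)[C@H]1O)[C@@H](O)C2 | target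

**Step count**

Total: 21 steps. Longest linear sequence: 16 steps (steps 1–11 and 17–21, from 1 to 27); the Weinreb amide 21 is made in 5 steps (12–16) from 8.

**Steps most likely to fail**

1. Step 9 (Friedel–Crafts closure). The C2 benzylic aryl ether may ionise in competition with the C4 acetate, which would cost the phenol and scramble C2. The open C4 cation may also escape acetoxonium control, which would erode the 3,4-trans selectivity or let the catechol ring close an indane. The fallback sets out from diol 9: treatment with MeC(OMe)3 and pyridinium p-toluenesulfonate in CH2Cl2 should give the cyclic orthoacetate F1. BF3·OEt2 or TMSOTf at −78 °C then removes methoxide and generates the acetoxonium ion 11 directly, at a temperature at which the aryl ether is inert, and the ring should close as in the main route. The fallback comes back at 12.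

2. Step 7 (epoxide opening). The electron-rich benzylic epoxide carbon may ionise partly on titanium, giving incomplete inversion at C2; the phenol may also attack through carbon, or isopropoxide may be transferred. The fallback sets out from 7: TBSCl and imidazole in DMF should give the silyl ether F2. Opening with the caesium salt of 8 (Cs2CO3, DMF, 80 °C) is a purely anionic SN2 process at the benzylic carbon, with no Lewis acid and no free carbinol to allow epoxide migration, and should give the C2 aryl ether F3. Bu4NF in THF removes the silyl group, and the fallback comes back at 9.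

3. Step 20 (Mitsunobu closure). The oxyphosphonium intermediate sits on a hindered, para-oxygenated benzylic carbon and may ionise, giving incomplete inversion at lower C2 or elimination. The fallback sets out from ketone 23 and forms the C8a–O1 bond instead, so the C2–O bond is never broken:
   - Reagent-controlled reduction in the Felkin–Anh sense with the (S)-proline-derived B-methyl oxazaborolidine [(S)-1-methyl-3,3-diphenyltetrahydropyrrolo[1,2-c][1,3,2]oxazaborole] and BH3·SMe2 (Corey–Bakshi–Shibata reduction) should give the syn (1S,2S) alcohol F4.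
   - Pd(PPh3)4 and morpholine remove the allyl group to give the phenol F5.
   - PhNTf2 and K2CO3 convert the phenol selectively into the aryl triflate F6.
   - Intramolecular palladium-catalysed etherification of the secondary alcohol (Pd(OAc)2, 2-(di-tert-butylphosphino)-1,1'-binaphthyl, K3PO4, toluene, 80 °C; Buchwald–Hartwig-type C–O coupling) closes the ring with retention at the carbinol carbon. The fallback comes back at 26.

**Further compounds**

F1 | step 9 | 4-[4,5-bis(benzyloxy)-2-bromophenyl]-5-{(R)-[3,4-bis(benzyloxy)phenyl][3-(benzyloxy)phenoxy]methyl}-2-methoxy-2-methyl-1,3-dioxolane (cyclic orthoacetate of 9) | COC1(C)OC(c2cc(OCc3ccccc3)c(OCc3ccccc3)cc2Br)[C@@H]([C@@H](c2ccc(OCc3ccccc3)c(OCc3ccccc3)c2)Oc2cccc(OCc3ccccc3)c2)O1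
F2 | step 7 | tert-butyldimethylsilyl ether of epoxy alcohol 7 (both carbinol epimers) | CC(C)(C)[Si](C)(C)OC(c1cc(OCc2ccccc2)c(OCc2ccccc2)cc1Br)[C@@H]1O[C@H]1c1ccc(OCc2ccccc2)c(OCc2ccccc2)c1
F3 | step 7 | 1-O-tert-butyldimethylsilyl ether of diol 9 (C2 aryl ether, free C3 hydroxyl, both C4 epimers) | CC(C)(C)[Si](C)(C)OC(c1cc(OCc2ccccc2)c(OCc2ccccc2)cc1Br)[C@H](O)[C@@H](c1ccc(OCc2ccccc2)c(OCc2ccccc2)c1)Oc1cccc(OCc2ccccc2)c1
F4 | step 20 | (1S,2S)-3-[2-(allyloxy)-4-(benzyloxy)phenyl]-2-(benzyloxy)-1-{4,5-bis(benzyloxy)-2-[(2R,3S,4R)-3,7-bis(benzyloxy)-2-[3,4-bis(benzyloxy)phenyl]chroman-4-yl]phenyl}propan-1-ol (syn; carbinol epimer of 24) | c1ccccc1COc1ccc2c(c1)O[C@H](c1ccc(OCc3ccccc3)c(OCc3ccccc3)c1)[C@@H](OCc1ccccc1)[C@@H]2c1cc(OCc2ccccc2)c(OCc2ccccc2)cc1[C@H](O)[C@@H](OCc1ccccc1)Cc1ccc(OCc2ccccc2)cc1OCC=C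
F5 | step 20 | (1S,2S)-2-(benzyloxy)-3-[4-(benzyloxy)-2-hydroxyphenyl]-1-{4,5-bis(benzyloxy)-2-[(2R,3S,4R)-3,7-bis(benzyloxy)-2-[3,4-bis(benzyloxy)phenyl]chroman-4-yl]phenyl}propan-1-ol | c1ccccc1COc1ccc2c(c1)O[C@H](c1ccc(OCc3ccccc3)c(OCc3ccccc3)c1)[C@@H](OCc1ccccc1)[C@@H]2c1cc(OCc2ccccc2)c(OCc2ccccc2)cc1[C@H](O)[C@@H](OCc1ccccc1)Cc1ccc(OCc2ccccc2)cc1O
F6 | step 20 | aryl trifluoromethanesulfonate of F5 (phenol oxygen sulfonylated, carbinol free) | c1ccccc1COc1ccc2c(c1)O[C@H](c1ccc(OCc3ccccc3)c(OCc3ccccc3)c1)[C@@H](OCc1ccccc1)[C@@H]2c1cc(OCc2ccccc2)c(OCc2ccccc2)cc1[C@H](O)[C@@H](OCc1ccccc1)Cc1ccc(OCc2ccccc2)cc1OS(=O)(=O)C(F)(F)F
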